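**Retrosynthetic overview**
1. Target 35 ⇒ penta-MOM flavanone 34 (global acetal removal) ⇒ chalcone 33 (C2–O1 bond, enantioselective 6-endo oxa-Michael) ⇒ acetophenone 26 + aldehyde 32 (Claisen–Schmidt).
2. 26 ⇒ lavandulyl arene 21 (aryl C–H → acetyl) ⇒ secondary boronic ester 16 (Zweifel 1,2-shift adds isopropenyl) ⇒ benzylic boronate 11 + homoprenyl carbamate 13. The key step is the stereospecific 1,2-shift of the benzylic carbon from boron to carbon, which sets the lavandulyl centre.
3. 11 ⇒ phenol 7 ⇒ resorcinol 1 by MOM-directed metalation (prenyl) and Ir C–H borylation/oxidation (third oxygen, the future O1, kept distinct from the other two).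
4. 32 ⇒ resorcinol 1 by the same borylation/oxidation, MOM protection and ortho-formylation.
5. Ring order: both benzene rings are bought as resorcinol; the only ring made is the pyranone C ring, closed in step 14.

Assumption: species that persist between two reagent additions are numbered as non-isolated intermediates; the THP acetal carbon of 8–11, 15, 16, 19–21 and 23–25 is an unassigned centre (epimer mixtures) that is removed in step 9.

Abbreviations: MOM = methoxymethyl; THP = oxan-2-yl; pin = pinacolato; prenyl = 3-methylbut-2-en-1-yl; (2R)-lavandulyl = (2R)-5-methyl-2-(prop-1-en-2-yl)hex-4-en-1-yl; ArA = 2,4-bis(methoxymethoxy)-3-prenyl-6-(oxan-2-yloxy)phenyl.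

**Route**

Step 1
Reactants: 1 resorcinol
Product: 2 1,3-bis(methoxymethoxy)benzene
Conditions: MOMCl, K2CO3, acetone, reflux
Reagents that add atoms: chloromethyl methyl ether (MOMCl), COCCl
Why: Williamson-type O-alkylation of both phenols protects the future 5- and 7-oxygens and installs the two cooperating directing groups for step 2.

Step 2
Reactants: 2 1,3-bis(methoxymethoxy)benzene; 3 prenyl bromide (1-bromo-3-methylbut-2-ene)
Product: 5 1,3-bis(methoxymethoxy)-2-(3-methylbut-2-en-1-yl)benzene, via aryllithium 4 (not isolated)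
Conditions: n-BuLi, THF, 0 °C; CuBr·SMe2 (10 mol %), 3, −78 °C → rt
Reagents that add atoms: none
Why: Directed ortho-metalation occurs only at C2, flanked by both MOM ethers, and Cu-catalysed SN2 allylation places the prenyl group between the two future 5- and 7-oxygens.

Step 3
Reactants: 5 1,3-bis(methoxymethoxy)-2-(3-methylbut-2-en-1-yl)benzene
Product: 7 3,5-bis(methoxymethoxy)-4-(3-methylbut-2-en-1-yl)phenol, via arylboronate 6 (not isolated)
Conditions: [Ir(OMe)(cod)]2 (1.5 mol %), dtbpy (3 mol %), B2pin2 (0.7 equiv), THF, 70 °C; then 2 M NaOH, 30 % H2O2, 0 °C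
Reagents that add atoms: hydrogen peroxide, OO
Why: Sterically controlled Ir-catalysed C–H borylation (Hartwig–Miyaura type) reacts only at C5, the one aryl C–H without an ortho substituent, and boronate oxidation gives the third oxygen as the only free phenol (future O1); the trisubstituted alkene should be inert.

Step 4
Reactants: 7 3,5-bis(methoxymethoxy)-4-(3-methylbut-2-en-1-yl)phenol
Product: 8 2-[3,5-bis(methoxymethoxy)-4-(3-methylbut-2-en-1-yl)phenoxy]oxane
Conditions: 3,4-dihydro-2H-pyran, PPTS (5 mol %), CH2Cl2, rt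
Reagents that add atoms: 3,4-dihydro-2H-pyran, C1=COCCC1
Why: PPTS-catalysed acetalisation masks the unique phenol as a THP ether that tolerates organolithiums, directs metalation like MOM and is later cleaved under acid too weak for MOM.

Step 5
Reactants: 8 2-[3,5-bis(methoxymethoxy)-4-(3-methylbut-2-en-1-yl)phenoxy]oxane
Product: 11 2-(ArA-methyl)-4,4,5,5-tetramethyl-1,3,2-dioxaborolane, via aryllithium 9 (not isolated), via chloromethyl borate complex 10 (not isolated)
Conditions: s-BuLi, TMEDA, THF, −78 °C; ClCH2Bpin, −78 °C → rt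
Reagents that add atoms: 2-(chloromethyl)-4,4,5,5-tetramethyl-1,3,2-dioxaborolane, ClCB1OC(C)(C)C(C)(C)O1
Why: Directed ortho-metalation at one of the two equivalent sites between OTHP and OMOM, then trapping on boron, gives an ate complex in which the aryl group shifts 1,2 from boron to carbon with loss of chloride (Matteson homologation).

Step 6
Reactants: 12 4-methylpent-3-en-1-ol
Product: 13 4-methylpent-3-en-1-yl N,N-diisopropylcarbamate
Conditions: iPr2NCOCl, Et3N, CH2Cl2, reflux
Reagents that add atoms: N,N-diisopropylcarbamoyl chloride, CC(C)N(C(C)C)C(Cl)=O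
Why: O-Carbamoylation gives the Hoppe carbamate, whose carbonyl directs the α-lithiation and whose oxygen is the leaving group of the 1,2-shift.

Step 7
Reactants: 11 2-(ArA-methyl)-4,4,5,5-tetramethyl-1,3,2-dioxaborolane; 13 4-methylpent-3-en-1-yl N,N-diisopropylcarbamate
Product: 16 2-[(2R)-1-ArA-5-methylhex-4-en-2-yl]-4,4,5,5-tetramethyl-1,3,2-dioxaborolane, via lithiated carbamate 14 (not isolated), via boronate complex 15 (not isolated)
Conditions: 13, s-BuLi, (−)-sparteine, Et2O, −78 °C, 5 h; 11, −78 °C, 1 h; then reflux, 16 h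
Reagents that add atoms: none
Why: Hoppe–Aggarwal lithiation–borylation: s-BuLi/(−)-sparteine removes the pro-S α-hydrogen to give the (S)-carbenoid, borylation proceeds with retention, and the benzylic carbon then shifts 1,2 from boron to carbon anti to the departing carbamate (inversion), a stereospecific 1,2-metallate rearrangement that forms the ArCH2–C bond and fixes the lavandulyl centre as R.

Step 8
Reactants: 16 2-[(2R)-1-ArA-5-methylhex-4-en-2-yl]-4,4,5,5-tetramethyl-1,3,2-dioxaborolane; 17 2-bromopropene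
Product: 21 2-{3,5-bis(methoxymethoxy)-2-[(2R)-lavandulyl]-4-prenylphenoxy}oxane, via isopropenyllithium 18 (not isolated), via alkenyl borate complex 19 (not isolated), via iodo boronic ester 20 (not isolated)
Conditions: 17, t-BuLi (2 equiv per 17), THF, −78 °C; 16, −78 °C; I2, THF/MeOH, −78 °C; NaOMe, MeOH, −78 °C → rt
Reagents that add atoms: none
Why: Zweifel olefination: iodine activation of the alkenyl borate triggers a second 1,2-shift of the secondary carbon from boron to carbon with retention, and methoxide-induced anti-elimination of boron and iodide leaves the isopropenyl group, completing the (R)-lavandulyl chain.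

Step 9
Reactants: 21 2-{3,5-bis(methoxymethoxy)-2-[(2R)-lavandulyl]-4-prenylphenoxy}oxane; 22 N-methoxy-N-methylacetamide
Product: 26 1-{2-hydroxy-4,6-bis(methoxymethoxy)-3-[(2R)-lavandulyl]-5-prenylphenyl}ethan-1-one, via aryllithium 23 (not isolated), via tetrahedral adduct 24 (not isolated), via THP ketone 25 (not isolated)
Conditions: s-BuLi, THF, −78 → −40 °C; 22, −78 → 0 °C; AcOH (3 equiv); then PPTS (0.3 equiv), MeOH, 40 °C
Reagents that add atoms: none
Why: Directed ortho-metalation of the last aryl C–H and Weinreb ketone synthesis (stable chelate, no over-addition) install the acetyl group, and mild acidic methanolysis removes only the THP acetal, releasing the ketone-chelated phenol that becomes O1.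

Step 10
Reactants: 2 1,3-bis(methoxymethoxy)benzene
Product: 28 3,5-bis(methoxymethoxy)phenol, via arylboronate 27 (not isolated)
Conditions: [Ir(OMe)(cod)]2 (1.5 mol %), dtbpy (3 mol %), B2pin2 (0.7 equiv), THF, 70 °C; then 2 M NaOH, 30 % H2O2, 0 °C
Reagents that add atoms: hydrogen peroxide, OO
Why: Ir-catalysed C–H borylation is sterically directed to C5 (meta to both MOM ethers) and boronate oxidation gives the phloroglucinol oxygenation pattern of the B ring.

Step 11
Reactants: 28 3,5-bis(methoxymethoxy)phenol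
Product: 29 1,3,5-tris(methoxymethoxy)benzene
Conditions: MOMCl, K2CO3, acetone, reflux
Reagents that add atoms: chloromethyl methyl ether (MOMCl), COCCl
Why: Williamson-type O-alkylation gives the C3-symmetric tris-acetal, so the next metalation has only one possible site.

Step 12
Reactants: 29 1,3,5-tris(methoxymethoxy)benzene
Product: 32 2,4,6-tris(methoxymethoxy)benzaldehyde, via aryllithium 30 (not isolated), via hemiaminal alkoxide 31 (not isolated)
Conditions: n-BuLi, THF, 0 °C; DMF, 0 °C → rt; AcOH, H2O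
Reagents that add atoms: N,N-dimethylformamide, CN(C)C=O
Why: Directed ortho-metalation between two MOM ethers followed by Bouveault-type formylation with DMF gives the aldehyde after collapse of the hemiaminal on work-up.

Step 13
Reactants: 26 1-{2-hydroxy-4,6-bis(methoxymethoxy)-3-[(2R)-lavandulyl]-5-prenylphenyl}ethan-1-one; 32 2,4,6-tris(methoxymethoxy)benzaldehyde
Product: 33 (2E)-1-{2-hydroxy-4,6-bis(methoxymethoxy)-3-[(2R)-lavandulyl]-5-prenylphenyl}-3-[2,4,6-tris(methoxymethoxy)phenyl]prop-2-en-1-one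
Conditions: KOH (50 % aq.), EtOH, rt → 40 °C, 48 h
Reagents that add atoms: none
Why: Claisen–Schmidt aldol condensation of the methyl ketone enolate with the non-enolisable aldehyde and E1cB dehydration give the E-chalcone; MOM ethers, alkenes and the non-acidic lavandulyl centre are stable to base.

Step 14
Reactants: 33 (2E)-1-{2-hydroxy-4,6-bis(methoxymethoxy)-3-[(2R)-lavandulyl]-5-prenylphenyl}-3-[2,4,6-tris(methoxymethoxy)phenyl]prop-2-en-1-one
Product: 34 (2S)-5,7-bis(methoxymethoxy)-8-[(2R)-lavandulyl]-6-prenyl-2-[2,4,6-tris(methoxymethoxy)phenyl]-2,3-dihydro-4H-chromen-4-one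
Conditions: 3,3′-bis(2,4,6-triisopropylphenyl)-BINOL N-triflylphosphoramide (10 mol %, enantiomer chosen for the 2S configuration of 34), 5 Å MS, toluene, −20 °C, stopped at full conversion
Reagents that add atoms: none
Why: Proposed new method: a confined chiral Brønsted acid protonates the unusually basic enone (the 2,4,6-trialkoxyphenyl group makes Cβ a stabilised benzylic, quinone-methide-like cation) and the 2′-OH, hydrogen-bonded to the chiral counter-anion, closes 6-endo onto one face of Cβ within the contact ion pair, forming the C ring and setting C2 as S under catalyst control (the sense for the chosen acid must be confirmed); the closest known reaction types are chiral phosphoric acid-catalysed additions of O-nucleophiles to in-situ quinone methides and acid-catalysed asymmetric aza-Michael cyclisation of 2′-aminochalcones, whereas no enantioselective cyclisation of an unactivated 2′-hydroxychalcone with a 2,6-dioxygenated B ring is known.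

Step 15
Reactants: 34 (2S)-5,7-bis(methoxymethoxy)-8-[(2R)-lavandulyl]-6-prenyl-2-[2,4,6-tris(methoxymethoxy)phenyl]-2,3-dihydro-4H-chromen-4-one
Product: 35 (2S)-5,7-dihydroxy-8-[(2R)-5-methyl-2-(prop-1-en-2-yl)hex-4-en-1-yl]-6-(3-methylbut-2-en-1-yl)-2-(2,4,6-trihydroxyphenyl)-2,3-dihydro-4H-chromen-4-one
Conditions: 3 M aq. HCl/MeOH (1:5), 40 °C, 2–4 h, Ar; cold work-up at pH ≈ 6
Reagents that add atoms: none
Why: Acid-catalysed transacetalisation to methanol (MOM cleavage) frees the five phenols; short time and moderate temperature are chosen to limit C2 epimerisation and acid cyclisation of the prenyl and isopropenyl groups.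

**Compound list**
1 | resorcinol (benzene-1,3-diol) | Oc1cccc(O)c1 | starting material
2 | 1,3-bis(methoxymethoxy)benzene | COCOc1cccc(OCOC)c1 | intermediate
3 | prenyl bromide (1-bromo-3-methylbut-2-ene) | CC(C)=CCBr | starting material
4 | [2,6-bis(methoxymethoxy)phenyl]lithium | [Li]c1c(OCOC)cccc1OCOC | intermediate
5 | 1,3-bis(methoxymethoxy)-2-(3-methylbut-2-en-1-yl)benzene | COCOc1cccc(OCOC)c1CC=C(C)C | intermediate
6 | 2-[3,5-bis(methoxymethoxy)-4-(3-methylbut-2-en-1-yl)phenyl]-4,4,5,5-tetramethyl-1,3,2-dioxaborolane | COCOc1cc(B2OC(C)(C)C(C)(C)O2)cc(OCOC)c1CC=C(C)C | intermediate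
7 | 3,5-bis(methoxymethoxy)-4-(3-methylbut-2-en-1-yl)phenol | COCOc1cc(O)cc(OCOC)c1CC=C(C)C | intermediate
8 | 2-[3,5-bis(methoxymethoxy)-4-(3-methylbut-2-en-1-yl)phenoxy]oxane (racemic acetal carbon) | COCOc1cc(OC2CCCCO2)cc(OCOC)c1CC=C(C)C | intermediate
9 | [2,4-bis(methoxymethoxy)-3-(3-methylbut-2-en-1-yl)-6-(oxan-2-yloxy)phenyl]lithium (ArA–Li) | [Li]c1c(OC2CCCCO2)cc(OCOC)c(CC=C(C)C)c1OCOC | intermediate
10 | lithium ArA(chloromethyl)(pinacolato)borate | [Li+].ClC[B-]1(OC(C)(C)C(C)(C)O1)c1c(OC2CCCCO2)cc(OCOC)c(CC=C(C)C)c1OCOC | intermediate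
11 | 2-(ArA-methyl)-4,4,5,5-tetramethyl-1,3,2-dioxaborolane | CC1(C)OB(Cc2c(OC3CCCCO3)cc(OCOC)c(CC=C(C)C)c2OCOC)OC1(C)C | intermediate
12 | 4-methylpent-3-en-1-ol | CC(C)=CCCO | starting material
13 | 4-methylpent-3-en-1-yl N,N-diisopropylcarbamate | CC(C)=CCCOC(=O)N(C(C)C)C(C)C | intermediate
14 | (1S)-1-lithio-4-methylpent-3-en-1-yl N,N-diisopropylcarbamate, (−)-sparteine complex | [Li][C@@H](CC=C(C)C)OC(=O)N(C(C)C)C(C)C | intermediate
15 | lithium (ArA-methyl)[(1S)-1-(diisopropylcarbamoyloxy)-4-methylpent-3-en-1-yl](pinacolato)borate | [Li+].CC1(C)O[B-](Cc2c(OC3CCCCO3)cc(OCOC)c(CC=C(C)C)c2OCOC)(OC1(C)C)[C@@H](CC=C(C)C)OC(=O)N(C(C)C)C(C)C | intermediate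
16 | 2-[(2R)-1-ArA-5-methylhex-4-en-2-yl]-4,4,5,5-tetramethyl-1,3,2-dioxaborolane | CC(C)=CC[C@H](Cc1c(OC2CCCCO2)cc(OCOC)c(CC=C(C)C)c1OCOC)B1OC(C)(C)C(C)(C)O1 | intermediate
17 | 2-bromopropene | CC(Br)=C | starting material
18 | (prop-1-en-2-yl)lithium | [Li]C(C)=C | intermediate
19 | lithium [(2R)-1-ArA-5-methylhex-4-en-2-yl](prop-1-en-2-yl)(pinacolato)borate | [Li+].C=C(C)[B-]1(OC(C)(C)C(C)(C)O1)[C@H](CC=C(C)C)Cc1c(OC2CCCCO2)cc(OCOC)c(CC=C(C)C)c1OCOC | intermediate
20 | 2-[(3R)-3-(ArA-methyl)-1-iodo-2,6-dimethylhept-5-en-2-yl]-4,4,5,5-tetramethyl-1,3,2-dioxaborolane (epimers at C2) | ICC(C)(B1OC(C)(C)C(C)(C)O1)[C@H](CC=C(C)C)Cc1c(OC2CCCCO2)cc(OCOC)c(CC=C(C)C)c1OCOC | intermediate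
21 | 2-{3,5-bis(methoxymethoxy)-2-[(2R)-5-methyl-2-(prop-1-en-2-yl)hex-4-en-1-yl]-4-(3-methylbut-2-en-1-yl)phenoxy}oxane | C=C(C)[C@H](CC=C(C)C)Cc1c(OC2CCCCO2)cc(OCOC)c(CC=C(C)C)c1OCOC | intermediate
22 | N-methoxy-N-methylacetamide | CC(=O)N(C)OC | starting material
23 | {2,4-bis(methoxymethoxy)-5-[(2R)-lavandulyl]-3-prenyl-6-(oxan-2-yloxy)phenyl}lithium | C=C(C)[C@H](CC=C(C)C)Cc1c(OC2CCCCO2)c([Li])c(OCOC)c(CC=C(C)C)c1OCOC | intermediate
24 | lithium 1-{4,6-bis(methoxymethoxy)-3-[(2R)-lavandulyl]-5-prenyl-2-(oxan-2-yloxy)phenyl}-1-[methoxy(methyl)amino]ethan-1-olate | C=C(C)[C@H](CC=C(C)C)Cc1c(OC2CCCCO2)c(C(C)(O[Li])N(C)OC)c(OCOC)c(CC=C(C)C)c1OCOC | intermediate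
25 | 1-{4,6-bis(methoxymethoxy)-3-[(2R)-lavandulyl]-5-prenyl-2-(oxan-2-yloxy)phenyl}ethan-1-one | C=C(C)[C@H](CC=C(C)C)Cc1c(OC2CCCCO2)c(C(C)=O)c(OCOC)c(CC=C(C)C)c1OCOC | intermediate
26 | 1-{2-hydroxy-4,6-bis(methoxymethoxy)-3-[(2R)-5-methyl-2-(prop-1-en-2-yl)hex-4-en-1-yl]-5-(3-methylbut-2-en-1-yl)phenyl}ethan-1-one | C=C(C)[C@H](CC=C(C)C)Cc1c(O)c(C(C)=O)c(OCOC)c(CC=C(C)C)c1OCOC | intermediate
27 | 2-[3,5-bis(methoxymethoxy)phenyl]-4,4,5,5-tetramethyl-1,3,2-dioxaborolane | COCOc1cc(OCOC)cc(B2OC(C)(C)C(C)(C)O2)c1 | intermediate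
28 | 3,5-bis(methoxymethoxy)phenol | COCOc1cc(O)cc(OCOC)c1 | intermediate
29 | 1,3,5-tris(methoxymethoxy)benzene | COCOc1cc(OCOC)cc(OCOC)c1 | intermediate
30 | [2,4,6-tris(methoxymethoxy)phenyl]lithium | [Li]c1c(OCOC)cc(OCOC)cc1OCOC | intermediate
31 | lithium (dimethylamino)[2,4,6-tris(methoxymethoxy)phenyl]methanolate | CN(C)C(O[Li])c1c(OCOC)cc(OCOC)cc1OCOC | intermediate
32 | 2,4,6-tris(methoxymethoxy)benzaldehyde | COCOc1cc(OCOC)c(C=O)c(OCOC)c1 | intermediate
33 | (2E)-1-{2-hydroxy-4,6-bis(methoxymethoxy)-3-[(2R)-lavandulyl]-5-prenylphenyl}-3-[2,4,6-tris(methoxymethoxy)phenyl]prop-2-en-1-one | C=C(C)[C@H](CC=C(C)C)Cc1c(O)c(C(=O)/C=C/c2c(OCOC)cc(OCOC)cc2OCOC)c(OCOC)c(CC=C(C)C)c1OCOC | intermediate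
34 | (2S)-5,7-bis(methoxymethoxy)-8-[(2R)-lavandulyl]-6-prenyl-2-[2,4,6-tris(methoxymethoxy)phenyl]-2,3-dihydro-4H-chromen-4-one | C=C(C)[C@H](CC=C(C)C)Cc1c(OCOC)c(CC=C(C)C)c(OCOC)c2c1O[C@H](c1c(OCOC)cc(OCOC)cc1OCOC)CC2=O | intermediate
35 | (2S)-5,7-dihydroxy-8-[(2R)-5-methyl-2-(prop-1-en-2-yl)hex-4-en-1-yl]-6-(3-methylbut-2-en-1-yl)-2-(2,4,6-trihydroxyphenyl)-2,3-dihydro-4H-chromen-4-one (CNP0163831.1) | C=C(C)[C@H](CC=C(C)C)Cc1c(O)c(CC=C(C)C)c(O)c2c1O[C@H](c1c(O)cc(O)cc1O)CC2=O | target

**Step count**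
Total: 15 steps. Longest linear sequence: 11 steps (1, 2, 3, 4, 5, 7, 8, 9, 13, 14, 15).

**Three steps most likely to fail**

Step 14 (the proposed acid-catalysed cyclisation). Risks are low reactivity, a low facial preference, product re-opening that erodes the C2 ratio, and acid-promoted addition of the 2′-OH to the lavandulyl isopropenyl group. The fallback uses known chemistry and sets out from chalcone 33: cyclisation under the classical thermodynamic conditions (NaOAc, EtOH, reflux) gives 34 together with its C2 epimer, the (2R)-penta-MOM flavanone F1. Because the lavandulyl centre is fixed the two are diastereomers and are separated by preparative HPLC on an amylose-type chiral phase, and F1 is returned to the NaOAc equilibration (ring opening to 33 and reclosure). The route is rejoined at 34.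

Step 15 (global acetal removal). The C2–O1 bond becomes benzylic to a 2,4,6-trihydroxyphenyl ring, so protic acid can epimerise C2 or open the ring, and it can add 5-/7-OH to the prenyl or isopropenyl alkenes. The fallback sets out from 34 and avoids protic acid: TESOTf/2,2′-bipyridyl (CH2Cl2, 0 °C) exchanges the aryl MOM ethers directly for silyl ethers to give the pentakis(triethylsilyl) flavanone F2, which is desilylated with HF·pyridine buffered with excess pyridine (THF, 0 °C). The route is rejoined at the target 35.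

Step 7 (the stereodefining 1,2-shift). Risks are competing allylic deprotonation or elimination of carbamate 13 next to the alkene, slow capture of the carbenoid by the crowded benzylic boronate 11, and reversal of ate-complex formation that lowers the enantiomer ratio. The fallback sets out from 11: vinyllithium (THF, −78 → 0 °C) gives the vinyl borate complex F3, which is coupled with 1-bromo-2-methylprop-1-ene under Pd(OAc)2/(Sp,Sp)-MandyPhos with KOTf (THF, 60 °C). Alkenyl-palladium binding to the vinyl group induces the same benzyl 1,2-shift from boron to carbon, and reductive elimination delivers 16 under catalyst control; the ligand antipode is used if an oxidised aliquot shows the S series. The route is rejoined at 16.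

**Further compounds**
F1 | step 14 | (2R)-5,7-bis(methoxymethoxy)-8-[(2R)-lavandulyl]-6-prenyl-2-[2,4,6-tris(methoxymethoxy)phenyl]-2,3-dihydro-4H-chromen-4-one | C=C(C)[C@H](CC=C(C)C)Cc1c(OCOC)c(CC=C(C)C)c(OCOC)c2c1O[C@@H](c1c(OCOC)cc(OCOC)cc1OCOC)CC2=O
F2 | step 15 | (2S)-8-[(2R)-lavandulyl]-6-prenyl-5,7-bis(triethylsilyloxy)-2-[2,4,6-tris(triethylsilyloxy)phenyl]-2,3-dihydro-4H-chromen-4-one | C=C(C)[C@H](CC=C(C)C)Cc1c(O[Si](CC)(CC)CC)c(CC=C(C)C)c(O[Si](CC)(CC)CC)c2c1O[C@H](c1c(O[Si](CC)(CC)CC)cc(O[Si](CC)(CC)CC)cc1O[Si](CC)(CC)CC)CC2=O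
F3 | step 7 | lithium (ArA-methyl)(ethenyl)(pinacolato)borate | [Li+].C=C[B-]1(OC(C)(C)C(C)(C)O1)Cc1c(OC2CCCCO2)cc(OCOC)c(CC=C(C)C)c1OCOC
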